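**Assumptions (one line each)**
- The target's three dihydrobenzofurans are trans, with configurations taken directly from the SMILES: DHB1 (stilbene end) is (2R,3R), DHB2 is (2S,3S), DHB3 (3,5-dihydroxyphenyl end) is (2R,3R). The alternating series is therefore built with alternating sulfide enantiomers.
- Vilsmeier formylation of 1-bromo-3,5-dimethoxybenzene is assumed to favour C2 over the hindered C4, with the minor isomer removed by chromatography.
- I assume the (2R,5R)-sulfide delivers the (2R,3R) ring and the (2S,5S)-sulfide the (2S,3S) ring. This mapping is to be confirmed by a small screen.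

## Retrosynthetic overview
1. Target ← global O-demethylation of the nonamethyl ether ← Heck installation of the (E)-4-methoxystyryl group on the terminal aryl bromide of a tris-dihydrobenzofuran.
2. Each trans-2,3-diaryl-dihydrobenzofuran (DHB) is disconnected, by the proposed catalytic asymmetric [4+1] step, into an o-quinone methide (from an o-hydroxybenzhydryl sulfone) and a 4-methoxybenzyl sulfonium ylide. The ylide is made from a chiral sulfide and a diazo compound.
3. Each benzhydrol comes from an aryllithium plus one common building block, 2-bromo-6-hydroxy-4-methoxybenzaldehyde.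
4. The chain grows outward from the 3,5-dimethoxyphenyl terminus. Rings form in the order DHB3, then DHB2, then DHB1. The stilbene is added last, then demethylation.

## Route

**Step 1**
Reactants: 1 (1-bromo-3,5-dimethoxybenzene); 2 (DMF)
Product: 3 (2-bromo-4,6-dimethoxybenzaldehyde)
Conditions: POCl3, DMF, 0 → 70 °C; then aq. NaOAc
Reagents that add atoms: DMF, CN(C)C=O (supplies the CHO carbon)
Why: Vilsmeier–Haack formylation occurs ortho to one OMe and para to the other, at the less hindered C2.

**Step 2**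
Reactants: 3
Product: 4 (2-bromo-6-hydroxy-4-methoxybenzaldehyde)
Conditions: BCl3 (1.1 equiv), CH2Cl2, −78 → 0 °C
Reagents that add atoms: none
Why: Chelation to the formyl group cleaves only the ortho OMe, leaving the para OMe and the Ar–Br intact (selective BCl3 demethylation).

**Step 3**
Reactants: 4; 1 (as 3,5-dimethoxyphenyllithium)
Product: 5 ((2-bromo-6-hydroxy-4-methoxyphenyl)(3,5-dimethoxyphenyl)methanol, racemic carbinol)
Conditions: (a) 4, NaH (1.0 equiv), THF, 0 °C; (b) 1, n-BuLi, THF, −78 °C, then add to (a), −78 → 0 °C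
Reagents that add atoms: none beyond the listed reactants (the aryl group comes from 1)
Why: 1,2-addition of an aryllithium to the aldehyde. The carbinol stereocentre is transient and is erased when the o-quinone methide forms in Step 5.

**Step 4**
Reactants: 5; 6 (sodium p-toluenesulfinate)
Product: 7 (3-bromo-2-[(3,5-dimethoxyphenyl)(tosyl)methyl]-5-methoxyphenol, racemic)
Conditions: 6 (3 equiv), HCO2H/CH2Cl2 (1:4), 25 °C
Reagents that add atoms: sodium p-toluenesulfinate, Cc1ccc(cc1)S(=O)[O-].[Na+] (adds Ts)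
Why: The electron-rich o-hydroxybenzhydrol ionises, through the o-quinone methide tautomer, and is trapped at sulfur by sulfinate. This is the standard route to base-labile o-quinone methide precursors.

**Step 5 (new step, ring DHB3)**
Reactants: 7; 8 (p-anisaldehyde tosylhydrazone)
Product: 9 ((2R,3R)-4-bromo-3-(3,5-dimethoxyphenyl)-6-methoxy-2-(4-methoxyphenyl)-2,3-dihydrobenzofuran)
Conditions: 8 (2.5 equiv), Cs2CO3 (4 equiv), Rh2(OAc)4 (1 mol%), (2R,5R)-2,5-dimethylthiolane (20 mol%), BnEt3NCl (10 mol%), 1,4-dioxane, 40 °C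
Reagents that add atoms: 8, COc1ccc(/C=N/NS(=O)(=O)c2ccc(C)cc2)cc1 (supplies the C2–H/4-methoxyphenyl unit)
Why: Proposed new method: sulfide-catalysed asymmetric [4+1] annulation of a hindered diaryl o-quinone methide with an aryl sulfonium ylide.
- Mechanism: Cs2CO3 converts 8 into 4-MeOC6H4CHN2, and Rh turns this into a carbene. The chiral C2-symmetric sulfide captures the carbene as an ylide. Base converts the sulfone-phenol into a phenoxide that expels sulfinate to give the achiral diaryl o-quinone methide, so both epimers of 7 converge. The ylide adds 1,4 to the exocyclic carbon, with the sulfide's chiral pocket choosing the face and setting C3. Phenoxide then displaces the sulfide in a 5-exo-tet closure with the two aryl groups anti, giving trans and setting C2.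
- Closest known chemistry: Aggarwal sulfide/Rh-carbene catalytic ylide chemistry, and achiral sulfonium-ylide [4+1] annulations of o-quinone methides.

**Step 6**
Reactants: 9; 4
Product: 10 (benzhydrol: (2-bromo-6-hydroxy-4-methoxyphenyl)[DHB3-4-yl]methanol, epimeric at the carbinol)
Conditions: 9, t-BuLi (2.0 equiv), THF, −78 °C, 10 min; then the sodium phenoxide of 4 (NaH, THF), −78 → 0 °C
Reagents that add atoms: none beyond the listed reactants
Why: Br/Li exchange at the C4 bromide, then 1,2-addition to the aldehyde. The DHB3 stereocentres are untouched, and the low temperature and short exchange time avoid E1cB ring opening.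

**Step 7**
Reactants: 10; 6
Product: 11 (benzhydryl tosyl sulfone)
Conditions: 6 (3 equiv), HCO2H/CH2Cl2 (1:4), 25 °C
Reagents that add atoms: sodium p-toluenesulfinate, Cc1ccc(cc1)S(=O)[O-].[Na+] (adds Ts)
Why: Same sulfone-forming reaction as Step 4. Any acid-induced C2 epimerisation of DHB3 re-closes to the thermodynamic trans isomer, and C3 is unaffected.

**Step 8 (new step, ring DHB2)**
Reactants: 11; 8
Product: 12 (bis-DHB aryl bromide: new ring (2S,3S), DHB3 ring (2R,3R))
Conditions: 8 (2.5 equiv), Cs2CO3 (4 equiv), Rh2(OAc)4 (1 mol%), (2S,5S)-2,5-dimethylthiolane (20 mol%), BnEt3NCl (10 mol%), 1,4-dioxane, 40 °C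
Reagents that add atoms: 8, COc1ccc(/C=N/NS(=O)(=O)c2ccc(C)cc2)cc1
Why: Proposed new method: same sulfide-catalysed [4+1] as Step 5. The enantiomeric sulfide places the ylide on the opposite o-quinone methide face, giving the (2S,3S) ring against the pre-existing (2R,3R) ring, with trans closure as before.

**Step 9**
Reactants: 12; 4
Product: 13 (benzhydrol on the bis-DHB bromide)
Conditions: 12, t-BuLi (2.0 equiv), THF, −78 °C, 10 min; then the sodium phenoxide of 4, −78 → 0 °C
Reagents that add atoms: none beyond the listed reactants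
Why: Br/Li exchange then 1,2-addition, as in Step 6.

**Step 10**
Reactants: 13; 6
Product: 14 (sulfone)
Conditions: 6 (3 equiv), HCO2H/CH2Cl2 (1:4), 25 °C
Reagents that add atoms: sodium p-toluenesulfinate, Cc1ccc(cc1)S(=O)[O-].[Na+] (adds Ts)
Why: Same sulfone formation as Step 4.

**Step 11 (new step, ring DHB1)**
Reactants: 14; 8
Product: 15 (tris-DHB aryl bromide, permethylated, (2R,3R)/(2S,3S)/(2R,3R))
Conditions: 8 (2.5 equiv), Cs2CO3 (4 equiv), Rh2(OAc)4 (1 mol%), (2R,5R)-2,5-dimethylthiolane (20 mol%), BnEt3NCl (10 mol%), 1,4-dioxane, 40 °C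
Reagents that add atoms: 8, COc1ccc(/C=N/NS(=O)(=O)c2ccc(C)cc2)cc1
Why: Proposed new method: same sulfide-catalysed [4+1] as Step 5, run on the most hindered o-quinone methide. Catalyst control sets C3 and the anti-closure sets trans C2.

**Step 12**
Reactants: 15; 16 (4-methoxystyrene)
Product: 17 (nonamethyl ether of the target, E-stilbene)
Conditions: Pd2(dba)3 (5 mol%), P(t-Bu)3·HBF4 (20 mol%), Cy2NMe, 1,4-dioxane, 100 °C
Reagents that add atoms: 16, C=Cc1ccc(OC)cc1 (supplies the styryl unit)
Why: Mizoroki–Heck coupling on the hindered aryl bromide with a bulky electron-rich phosphine and a mild amine base. It gives the E-alkene and leaves the six DHB stereocentres untouched, since the amine is too weak to cause E1cB.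

**Step 13**
Reactants: 17
Product: 18 (Miyabenol A)
Conditions: BBr3 (4 equiv per OMe), CH2Cl2, −78 → 0 °C; quench with MeOH
Reagents that add atoms: none
Why: BBr3 cleaves all nine aryl methyl ethers. C3 stereocentres are not ionisable, and any transient C2 ionisation re-closes to trans.

## Compound list
1 | 1-bromo-3,5-dimethoxybenzene | COc1cc(Br)cc(OC)c1 | starting material
2 | N,N-dimethylformamide | CN(C)C=O | starting material
3 | 2-bromo-4,6-dimethoxybenzaldehyde | COc1cc(OC)c(C=O)c(Br)c1 | intermediate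
4 | 2-bromo-6-hydroxy-4-methoxybenzaldehyde | COc1cc(O)c(C=O)c(Br)c1 | intermediate
5 | (2-bromo-6-hydroxy-4-methoxyphenyl)(3,5-dimethoxyphenyl)methanol | COc1cc(OC)cc(c1)C(O)c1c(O)cc(OC)cc1Br | intermediate
6 | sodium p-toluenesulfinate | Cc1ccc(cc1)S(=O)[O-].[Na+] | starting material
7 | 3-bromo-2-[(3,5-dimethoxyphenyl)(tosyl)methyl]-5-methoxyphenol | COc1cc(OC)cc(c1)C(c2c(O)cc(OC)cc2Br)S(=O)(=O)c3ccc(C)cc3 | intermediate
8 | p-anisaldehyde tosylhydrazone | COc1ccc(/C=N/NS(=O)(=O)c2ccc(C)cc2)cc1 | starting material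
9 | (2R,3R)-4-bromo-3-(3,5-dimethoxyphenyl)-6-methoxy-2-(4-methoxyphenyl)-2,3-dihydrobenzofuran | Brc2cc(OC)cc5c2[C@@H](c2cc(OC)cc(OC)c2)[C@H](c2ccc(OC)cc2)O5 | intermediate
10 | benzhydrol from 9 and 4 | OC(c2c(O)cc(OC)cc2Br)c2cc(OC)cc5c2[C@@H](c2cc(OC)cc(OC)c2)[C@H](c2ccc(OC)cc2)O5 | intermediate
11 | tosyl sulfone from 10 | Cc1ccc(cc1)S(=O)(=O)C(c2c(O)cc(OC)cc2Br)c2cc(OC)cc5c2[C@@H](c2cc(OC)cc(OC)c2)[C@H](c2ccc(OC)cc2)O5 | intermediate
12 | bis-DHB aryl bromide, (2S,3S) ring attached to (2R,3R) ring | Brc2cc(OC)cc4c2[C@H](c2cc(OC)cc5c2[C@@H](c2cc(OC)cc(OC)c2)[C@H](c2ccc(OC)cc2)O5)[C@@H](c2ccc(OC)cc2)O4 | intermediate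
13 | benzhydrol from 12 and 4 | OC(c2c(O)cc(OC)cc2Br)c2cc(OC)cc4c2[C@H](c2cc(OC)cc5c2[C@@H](c2cc(OC)cc(OC)c2)[C@H](c2ccc(OC)cc2)O5)[C@@H](c2ccc(OC)cc2)O4 | intermediate
14 | tosyl sulfone from 13 | Cc1ccc(cc1)S(=O)(=O)C(c2c(O)cc(OC)cc2Br)c2cc(OC)cc4c2[C@H](c2cc(OC)cc5c2[C@@H](c2cc(OC)cc(OC)c2)[C@H](c2ccc(OC)cc2)O5)[C@@H](c2ccc(OC)cc2)O4 | intermediate
15 | tris-DHB aryl bromide, permethylated | Brc2cc(OC)cc3c2[C@@H](c2cc(OC)cc4c2[C@H](c2cc(OC)cc5c2[C@@H](c2cc(OC)cc(OC)c2)[C@H](c2ccc(OC)cc2)O5)[C@@H](c2ccc(OC)cc2)O4)[C@H](c2ccc(OC)cc2)O3 | intermediate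
16 | 4-methoxystyrene | C=Cc1ccc(OC)cc1 | starting material
17 | nonamethyl ether of Miyabenol A | COc1ccc(/C=C/c2cc(OC)cc3c2[C@@H](c2cc(OC)cc4c2[C@H](c2cc(OC)cc5c2[C@@H](c2cc(OC)cc(OC)c2)[C@H](c2ccc(OC)cc2)O5)[C@@H](c2ccc(OC)cc2)O4)[C@H](c2ccc(OC)cc2)O3)cc1 | intermediate
18 | Miyabenol A | Oc1ccc(/C=C/c2cc(O)cc3c2[C@@H](c2cc(O)cc4c2[C@H](c2cc(O)cc5c2[C@@H](c2cc(O)cc(O)c2)[C@H](c2ccc(O)cc2)O5)[C@@H](c2ccc(O)cc2)O4)[C@H](c2ccc(O)cc2)O3)cc1 | target

## Totals
Total steps: 13. Longest linear sequence: 13 (1 → 3 → 4 → 5 → 7 → 9 → 10 → 11 → 12 → 13 → 14 → 15 → 17 → 18, with 4 also fed in as a side branch at Steps 3, 6 and 9).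

## Three steps most likely to fail
1. **Steps 5, 8 and 11 (proposed sulfide-catalysed asymmetric [4+1]).** The risks are low ee or dr on the very hindered o-quinone methides, and Rh-carbene O–H insertion into the phenoxide.
   - Fallback (known chemistry): use the achiral Xiao-type [4+1] with (4-methoxybenzyl)dimethylsulfonium bromide and Cs2CO3. Resolve racemic 9 by chiral HPLC, then carry each later diastereomeric pair through separation on silica/HPLC.
2. **Steps 6 and 9 (hindered aryllithium addition).** The chain aryllithium may fail to add to the ortho,ortho-disubstituted salicylaldehyde, or may cause E1cB ring opening of a DHB.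
   - Fallback: convert the aryl bromide to the pinacol boronate (Miyaura borylation), then add it to the aldehyde using Rh(I)-catalysed 1,2-addition.
3. **Step 13 (global BBr3 demethylation of nine OMe groups).** The DHB benzylic C–O bonds and the stilbene may degrade.
   - Fallback: rebuild the route with MOM ethers on every phenol, using MOM-protected analogues of 1, 4, 8 and 16. Remove them in the last step with HCl/MeOH at 40 °C.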